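All constants were drawn at random within sensible limits; the rest is arithmetic.

The coupling makes and unmakes product and released group one for one, so their concentrations stay equal, and its back reaction runs as kr, the forward constant over the equilibrium constant, times the square of the product concentration P.

| flask | starting material | partner | temperature | time |
|---|---|---|---|---|
| violet | 20 mM | 1.30 equiv | 30 °C | 3.0 h |
| blue | 20 mM | 1.30 equiv | −20 °C | 3.0 h |
| grey | 20 mM | 1.30 equiv | 5 °C | 3.0 h |

    starting material + partner ⇌ product + released group (K1 = 1.1, k1 = 1.93 /M/min, Ea1 = 49.0 kJ/mol, ΔH1 = −36.0 kJ/mol)
    2 partner → homo dimer (k2 = 4.65 /M/min, Ea2 = 58.0 kJ/mol)
    partner → decomposed reagent (k3 = 0.0468 /min, Ea3 = 84.0 kJ/mol)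
    (constants at −20 °C)

- two of one species on the left: rate k times its square, two consumed each time
- the list of constants is for −20 °C, to be carried to other temperatures by the activation energies and enthalpies

* which flask leads in amount of product, in percent of the starting material charged ("all alike" within 1.5 percentage points) (violet / blue / grey / all alike)
* how much product is there at the end, in percent of the starting material charged: violet
* how much product is there at the end, in percent of the starting material charged: blue
* how much product is there at the end, in percent of the starting material charged: grey

Partner, although charged at 1.30 equiv, is the reagent to follow as the limiting reagent, and this ledger by hand is for blue, with starting material held at its charge. Of the 26.0 mM of partner, the homo dimer route takes 13.7 mM. The remaining 12.3 mM divides between the coupling and decomposition, whose first-order rates stand in a fixed ratio. The coupling's share f is 0.452, so the product entry is 5.58 mM and the decomposed reagent entry is 6.72 mM, and the books close.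

The books then reopen. Each product unmade returns a partner, and in this reckoning a share f of it couples again while the rest decomposes. P therefore falls as the drain constant c times the square of P, where c is kr times the share that does not come back; for blue c is 9.62 × 10⁻⁴ /mM/min. The reciprocal of P climbs in a straight line with slope c. With the ledger's product entry taken as the value at the start, this reckoning gives blue 2.84 mM at 3.0 h, or 14.2%.

Carried by the activation energies and the enthalpy, c is 0.0558 /mM/min for grey and 1.30 /mM/min for violet. With the slope term taken for the reciprocal at 3.0 h, this reckoning gives grey about 0.498% and violet about 0.0213%, so it puts blue ahead.

The forecast names blue, with 13% for blue, 0.48% for grey and 0.021% for violet, its blue figure lying below the reckoning above, and it concludes: “The coldest flask wins.”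

The simulation puts blue in the lead, with 13.3% in blue, 0.479% in grey and 0.0213% in violet.

Blue holds 3.48 mM of released group at 1.50 h, and its drain constant 9.62 × 10⁻⁴ /mM/min carries that to 2.67 mM at 3.00 h, where the flask shows 2.66 mM. The neighbour is grey read at 2.0 h. Grey's 0.185 mM at 1.50 h, carried with 0.0558 /mM/min, gives 0.141 mM. That neighbour reading shows 0.141 mM of released group, with product at 0.706%.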